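A direct plan would open (S)-glycidyl trityl ether A1 with the alkoxide of (4E,6E,8E)-dodeca-4,6,8-trien-1-ol A2 to give secondary alcohol A3, would esterify A3 with unprotected 4-hydroxybenzoic acid under Mitsunobu inversion to give trityl-protected ester A4, and would detritylate A4 with acid; A2 would come from iodotriene A5.
Its weakest steps would be:
- the Mitsunobu esterification: a hindered secondary alcohol, a free phenol as a second acidic site, and elimination or incomplete inversion at the only stereocentre;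
- the acidic detritylation: it would free the primary hydroxyl beside the 2-O-acyl group and invite acyl migration;
- the chromium-mediated iodo-olefination towards A5: a large excess of CrCl2 and a light-sensitive iodide that cannot be stored.

The new route disconnects the C2–O(acyl) bond as an electrophilic oxygenation. It exploits the fact that C3 of the glycerol unit, the carbon of the free CH2OH, can be an aldehyde carbon: the achiral 3-(trienyloxy)propanal forms an enamine at C2, which a chiral pyrrolidine catalyst directs onto a diaroyl peroxide, and the aldehyde is reduced in the same flask. One operation thus creates the C2 stereocentre, places the aroyl group on the secondary oxygen and leaves O3 as the only free hydroxyl. No glycidol opening, no inversion at C2, no trityl group and no acid beside the ester are needed; the triene comes from a Julia–Kocienski olefination, without chromium or an iodotriene.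

Key step: step 8

Assumption: the (2S) target is the 1-O-alkyl-2-O-acyl-sn-glycerol enantiomer; both antipodes of the prolinol silyl ether catalyst are commercial and the (R)-form is the one needed. TBS stands for tert-butyldimethylsilyl.

Step 1
Reactants: 1 3,3-diethoxypropan-1-ol; 2 1,4-dibromobutane
Product: 4 1-bromo-4-(3,3-diethoxypropoxy)butane, via sodium alkoxide 3 (not isolated)
Conditions: NaH (1.05 equiv), THF, 0 °C; then 2 (4 equiv), Bu4NI (5 mol %), THF/DMF, rt to 45 °C; excess 2 distilled off
Reagents that add atoms: none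
Why: Williamson ether synthesis, in which the primary alkoxide should displace one bromide of the dibromide by SN2 while the excess of 2 suppresses double alkylation and the acetal is inert to base.

Step 2
Reactants: 4 1-bromo-4-(3,3-diethoxypropoxy)butane; 5 1-phenyl-1H-tetrazole-5-thiol
Product: 7 5-{[4-(3,3-diethoxypropoxy)butyl]sulfanyl}-1-phenyl-1H-tetrazole, via potassium thiolate 6 (not isolated)
Conditions: 5 (1.1 equiv), K2CO3 (1.5 equiv), acetone, rt to 50 °C
Reagents that add atoms: none
Why: SN2 S-alkylation of the soft tetrazolethiolate by the primary bromide, which should leave acetal and ether untouched.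

Step 3
Reactants: 7 5-{[4-(3,3-diethoxypropoxy)butyl]sulfanyl}-1-phenyl-1H-tetrazole
Product: 9 5-{[4-(3,3-diethoxypropoxy)butyl]sulfonyl}-1-phenyl-1H-tetrazole, via sulfoxide 8 (not isolated)
Conditions: mCPBA (3 equiv), NaHCO3 (5 equiv), CH2Cl2, 0 °C to rt, 16 h
Reagents that add atoms: 3-chloroperoxybenzoic acid (mCPBA), O=C(OO)c1cccc(Cl)c1
Why: peracid oxidation of the sulfide through the sulfoxide to the sulfone, with NaHCO3 as buffer so that the acid-labile acetal should survive.

Step 4
Reactants: 9 5-{[4-(3,3-diethoxypropoxy)butyl]sulfonyl}-1-phenyl-1H-tetrazole; 10 (2E,4E)-octa-2,4-dienal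
Product: 12 (4E,6E,8E)-1-(3,3-diethoxypropoxy)dodeca-4,6,8-triene, via potassium sulfonyl carbanion 11 (not isolated)
Conditions: KN(SiMe3)2 (1.05 equiv), DME, −60 °C, 20 min; then 10 (1.2 equiv), −60 °C to rt, dark; aq NH4Cl
Reagents that add atoms: none
Why: Julia–Kocienski olefination, in which the metalated phenyltetrazolyl sulfone adds to the aldehyde and Smiles rearrangement with loss of SO2 and tetrazololate should form the new C4=C5 bond with (E)-geometry (favoured by potassium in DME), the (E,E)-diene of 10 being carried through unchanged.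

Step 5
Reactants: 12 (4E,6E,8E)-1-(3,3-diethoxypropoxy)dodeca-4,6,8-triene
Product: 13 3-[(4E,6E,8E)-dodeca-4,6,8-trien-1-yloxy]propanal
Conditions: 1 M aq HCl/THF 1:4, 0 °C to rt, 1 h, argon, dark; NaHCO3; used at once
Reagents that add atoms: water, O
Why: acid-catalysed acetal hydrolysis under conditions mild enough that the conjugated triene should not be protonated and the β-alkoxy aldehyde should not eliminate.

Step 6
Reactants: 14 4-hydroxybenzoic acid
Product: 16 4-[(tert-butyldimethylsilyl)oxy]benzoic acid, via silyl ester 15 (not isolated)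
Conditions: TBSCl (2.3 equiv), imidazole (5 equiv), DMF, rt, 12 h; then AcOH/THF/H2O 3:1:1, rt, 2 h
Reagents that add atoms: tert-butyldimethylsilyl chloride, CC(C)(C)[Si](C)(C)Cl
Why: imidazole-promoted silylation of both acidic hydroxyls followed by selective hydrolysis of the far more labile silyl ester, which should leave the aryl silyl ether in place.

Step 7
Reactants: 16 4-[(tert-butyldimethylsilyl)oxy]benzoic acid
Product: 18 bis{4-[(tert-butyldimethylsilyl)oxy]benzoyl} peroxide, via peroxy acid 17 (not isolated)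
Conditions: 16 (2.0 equiv), DCC (N,N'-dicyclohexylcarbodiimide, 2.0 equiv), 50% aq H2O2 (1.0 equiv), CH2Cl2/Et2O, 0 °C, 2 h; urea filtered off; kept cold as a stock solution and never heated or taken to dryness on scale
Reagents that add atoms: hydrogen peroxide, OO; 4-[(tert-butyldimethylsilyl)oxy]benzoic acid (second molecule of 16), CC(C)(C)[Si](C)(C)Oc1ccc(cc1)C(O)=O
Why: carbodiimide-mediated diacyl peroxide synthesis that joins two molecules of 16 through one molecule of H2O2, in which H2O2 attacks the O-acylisourea of the first molecule to give peroxy acid 17 and this is acylated by the O-acylisourea of the second molecule, under neutral conditions that the aryl silyl ether should tolerate.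

Step 8
Reactants: 13 3-[(4E,6E,8E)-dodeca-4,6,8-trien-1-yloxy]propanal; 18 bis{4-[(tert-butyldimethylsilyl)oxy]benzoyl} peroxide
Product: 20 (2S)-1-[(4E,6E,8E)-dodeca-4,6,8-trien-1-yloxy]-3-hydroxypropan-2-yl 4-[(tert-butyldimethylsilyl)oxy]benzoate, via (2R)-2-aroyloxy aldehyde 19 (not isolated)
Conditions: (R)-2-[diphenyl(trimethylsilyloxy)methyl]pyrrolidine (10 mol %), hydroquinone (10 mol %), 18 (1.2 equiv), THF, 0 °C, argon, dark; then MeOH, NaBH4 (2 equiv), −20 °C, 15 min; pH 7 phosphate buffer
Reagents that add atoms: none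
Why: Enamine catalysis, with organocatalytic α-benzoyloxylation of aldehydes by diacyl peroxides as the closest known reaction type: aldehyde 13 condenses with the secondary amine to the (E)-enamine, whose C2 attacks one peroxide oxygen of 18 in an SN2 displacement that expels a carboxylate, and hydrolysis of the iminium ion releases the catalyst and aldehyde 19, which NaBH4 reduces at once to the primary alcohol. No ring is closed. The single new stereocentre C2 is set by the catalyst, whose diphenyl(silyloxy)methyl group shields one face of the s-trans enamine so that the O–O bond is attacked from the open face, which for the (R)-catalyst should give (2R)-19; the descriptor becomes (2S) in 20 only because CH2OH ranks below CH2O-alkyl, no bond at C2 being touched in the reduction. The step needs chemoselectivity for the enamine over the triene, which the far higher nucleophilicity of the enamine, the low temperature, the electron-rich and therefore less electrophilic peroxide, and hydroquinone as radical-chain inhibitor should secure. It needs mono-oxygenation at one position, which is inherent because C2 is the only enolisable carbon and the hindered product aldehyde re-forms an enamine only slowly. Acyl migration cannot occur before the reduction because C3 is then a carbonyl carbon, and the reduction is run cold, briefly and quenched at pH 7 so that the aroyl group should stay on O2.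

Step 9
Reactants: 20 (2S)-1-[(4E,6E,8E)-dodeca-4,6,8-trien-1-yloxy]-3-hydroxypropan-2-yl 4-[(tert-butyldimethylsilyl)oxy]benzoate
Product: 21 (2S)-1-[(4E,6E,8E)-dodeca-4,6,8-trien-1-yloxy]-3-hydroxypropan-2-yl 4-hydroxybenzoate (CNP0352133.1)
Conditions: Bu4NF (1.1 equiv), AcOH (1.5 equiv), THF, 0 °C, 20 min; pH 6 buffer; fast chromatography on boric-acid-treated silica
Reagents that add atoms: none
Why: fluoride-induced cleavage of the aryl silyl ether, buffered with acetic acid so that no alkoxide forms, which should leave the ester on O2, the triene and C2 untouched.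

## Compound list

1 | 3,3-diethoxypropan-1-ol | CCOC(OCC)CCO | starting material
2 | 1,4-dibromobutane | BrCCCCBr | starting material
3 | sodium 3,3-diethoxypropan-1-olate (not isolated) | CCOC(OCC)CC[O-].[Na+] | intermediate
4 | 1-bromo-4-(3,3-diethoxypropoxy)butane | CCOC(OCC)CCOCCCCBr | intermediate
5 | 1-phenyl-1H-tetrazole-5-thiol | Sc1nnnn1-c1ccccc1 | starting material
6 | potassium 1-phenyl-1H-tetrazole-5-thiolate (not isolated) | [K+].[S-]c1nnnn1-c1ccccc1 | intermediate
7 | 5-{[4-(3,3-diethoxypropoxy)butyl]sulfanyl}-1-phenyl-1H-tetrazole | CCOC(OCC)CCOCCCCSc1nnnn1-c1ccccc1 | intermediate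
8 | 5-{[4-(3,3-diethoxypropoxy)butyl]sulfinyl}-1-phenyl-1H-tetrazole (racemic at sulfur, not isolated) | CCOC(OCC)CCOCCCCS(=O)c1nnnn1-c1ccccc1 | intermediate
9 | 5-{[4-(3,3-diethoxypropoxy)butyl]sulfonyl}-1-phenyl-1H-tetrazole | CCOC(OCC)CCOCCCCS(=O)(=O)c1nnnn1-c1ccccc1 | intermediate
10 | (2E,4E)-octa-2,4-dienal | CCC/C=C/C=C/C=O | starting material
11 | potassium salt of the α-sulfonyl carbanion of 9 (not isolated) | CCOC(OCC)CCOCCC[CH-]S(=O)(=O)c1nnnn1-c1ccccc1.[K+] | intermediate
12 | (4E,6E,8E)-1-(3,3-diethoxypropoxy)dodeca-4,6,8-triene | CCC/C=C/C=C/C=C/CCCOCCC(OCC)OCC | intermediate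
13 | 3-[(4E,6E,8E)-dodeca-4,6,8-trien-1-yloxy]propanal | CCC/C=C/C=C/C=C/CCCOCCC=O | intermediate
14 | 4-hydroxybenzoic acid | OC(=O)c1ccc(O)cc1 | starting material
15 | tert-butyldimethylsilyl 4-[(tert-butyldimethylsilyl)oxy]benzoate (not isolated) | CC(C)(C)[Si](C)(C)Oc1ccc(cc1)C(=O)O[Si](C)(C)C(C)(C)C | intermediate
16 | 4-[(tert-butyldimethylsilyl)oxy]benzoic acid | CC(C)(C)[Si](C)(C)Oc1ccc(cc1)C(O)=O | intermediate
17 | 4-[(tert-butyldimethylsilyl)oxy]peroxybenzoic acid (not isolated) | CC(C)(C)[Si](C)(C)Oc1ccc(cc1)C(=O)OO | intermediate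
18 | bis{4-[(tert-butyldimethylsilyl)oxy]benzoyl} peroxide | CC(C)(C)[Si](C)(C)Oc1ccc(cc1)C(=O)OOC(=O)c1ccc(O[Si](C)(C)C(C)(C)C)cc1 | intermediate
19 | (2R)-1-[(4E,6E,8E)-dodeca-4,6,8-trien-1-yloxy]-3-oxopropan-2-yl 4-[(tert-butyldimethylsilyl)oxy]benzoate (not isolated) | CCC/C=C/C=C/C=C/CCCOC[C@H](C=O)OC(=O)c1ccc(O[Si](C)(C)C(C)(C)C)cc1 | intermediate
20 | (2S)-1-[(4E,6E,8E)-dodeca-4,6,8-trien-1-yloxy]-3-hydroxypropan-2-yl 4-[(tert-butyldimethylsilyl)oxy]benzoate | CCC/C=C/C=C/C=C/CCCOC[C@H](CO)OC(=O)c1ccc(O[Si](C)(C)C(C)(C)C)cc1 | intermediate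
21 | (2S)-1-[(4E,6E,8E)-dodeca-4,6,8-trien-1-yloxy]-3-hydroxypropan-2-yl 4-hydroxybenzoate (CNP0352133.1) | CCC/C=C/C=C/C=C/CCCOC[C@H](CO)OC(=O)c1ccc(O)cc1 | target

Total step count: 9. Longest linear sequence: 7 (steps 1, 2, 3, 4, 5, 8, 9); steps 6 and 7 form the two-step peroxide branch.

Steps most likely to fail

Step 8 (key step). The peroxide, or aroyloxy radicals formed from it, may attack the triene; the enamine may expel the β-alkoxy group (retro-oxa-Michael); or facial control may be incomplete. The fallback takes C2 from the chiral pool, sets out from 1,4-dibromobutane 2 and comes back to the route at 20. (R)-Solketal would be alkylated with excess 2 (NaH, THF/DMF) to (4R)-4-[(4-bromobutoxy)methyl]-2,2-dimethyl-1,3-dioxolane F1. Thiol 5 with K2CO3 would give 5-[(4-{[(4R)-2,2-dimethyl-1,3-dioxolan-4-yl]methoxy}butyl)sulfanyl]-1-phenyl-1H-tetrazole F2, and mCPBA/NaHCO3 the corresponding sulfone F3. Julia–Kocienski olefination of F3 with 10 (KN(SiMe3)2, DME, −60 °C) would give (4R)-4-{[(4E,6E,8E)-dodeca-4,6,8-trien-1-yloxy]methyl}-2,2-dimethyl-1,3-dioxolane F4. Aqueous acetic acid would free (2S)-3-[(4E,6E,8E)-dodeca-4,6,8-trien-1-yloxy]propane-1,2-diol F5, and trityl chloride in pyridine would mask its primary hydroxyl as (2R)-1-[(4E,6E,8E)-dodeca-4,6,8-trien-1-yloxy]-3-(trityloxy)propan-2-ol F6. Acid 16 with DCC and 4-(dimethylamino)pyridine would acylate O2 with retention to the (2R)-ester F7, and BF3·OEt2/MeOH in CH2Cl2 at 0 °C would remove the trityl group to give 20.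

Step 4. The (E)-selectivity at the new C4=C5 bond may be incomplete, or the sulfonyl carbanion may deprotonate the dienal at its vinylogous position instead of adding. The fallback forms this bond by a [3,3]-sigmatropic rearrangement, sets out from dienal 10 and comes back at 12. CH2=CHMgBr (THF, −78 °C) would add 1,2 to give racemic (4E,6E)-deca-1,4,6-trien-3-ol F8. Johnson–Claisen rearrangement (triethyl orthoacetate, catalytic propionic acid, 135 °C) through a chair transition state at the unsubstituted vinyl terminus would give ethyl (4E,6E,8E)-dodeca-4,6,8-trienoate F9. LiAlH4 in Et2O at 0 °C would give (4E,6E,8E)-dodeca-4,6,8-trien-1-ol F10, the same alcohol as A2, and MsCl/Et3N its methanesulfonate F11. Displacement of F11 by the sodium alkoxide of 1 (NaH, DMF) would give 12.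

Step 9. The aroyl group may migrate from O2 to O3 under fluoride or on silica. The fallback changes the phenol mask to an acetate that is removed enzymatically at neutral pH, sets out from aldehyde 13 and comes back at 21. Commercial 4-acetoxybenzoic acid with DCC and H2O2 would give bis(4-acetoxybenzoyl) peroxide F12. Under the conditions of step 8, F12 and 13 would give, through the (2R)-aldehyde F13, (2S)-1-[(4E,6E,8E)-dodeca-4,6,8-trien-1-yloxy]-3-hydroxypropan-2-yl 4-acetoxybenzoate F14. Immobilised lipase B from Candida antarctica with n-butanol in tert-butyl methyl ether at rt would transfer the aryl acetate to butanol and should give 21 directly, the hindered secondary benzoate being no substrate.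

## Further compounds

F1 | step 8 | (4R)-4-[(4-bromobutoxy)methyl]-2,2-dimethyl-1,3-dioxolane | CC1(C)OC[C@@H](COCCCCBr)O1
F2 | step 8 | 5-[(4-{[(4R)-2,2-dimethyl-1,3-dioxolan-4-yl]methoxy}butyl)sulfanyl]-1-phenyl-1H-tetrazole | CC1(C)OC[C@@H](COCCCCSc2nnnn2-c2ccccc2)O1
F3 | step 8 | 5-[(4-{[(4R)-2,2-dimethyl-1,3-dioxolan-4-yl]methoxy}butyl)sulfonyl]-1-phenyl-1H-tetrazole | CC1(C)OC[C@@H](COCCCCS(=O)(=O)c2nnnn2-c2ccccc2)O1
F4 | step 8 | (4R)-4-{[(4E,6E,8E)-dodeca-4,6,8-trien-1-yloxy]methyl}-2,2-dimethyl-1,3-dioxolane | CCC/C=C/C=C/C=C/CCCOC[C@@H]1COC(C)(C)O1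
F5 | step 8 | (2S)-3-[(4E,6E,8E)-dodeca-4,6,8-trien-1-yloxy]propane-1,2-diol | CCC/C=C/C=C/C=C/CCCOC[C@H](CO)O
F6 | step 8 | (2R)-1-[(4E,6E,8E)-dodeca-4,6,8-trien-1-yloxy]-3-(trityloxy)propan-2-ol | CCC/C=C/C=C/C=C/CCCOC[C@H](COC(c1ccccc1)(c1ccccc1)c1ccccc1)O
F7 | step 8 | (2R)-1-[(4E,6E,8E)-dodeca-4,6,8-trien-1-yloxy]-3-(trityloxy)propan-2-yl 4-[(tert-butyldimethylsilyl)oxy]benzoate | CCC/C=C/C=C/C=C/CCCOC[C@H](COC(c1ccccc1)(c1ccccc1)c1ccccc1)OC(=O)c1ccc(O[Si](C)(C)C(C)(C)C)cc1
F8 | step 4 | (4E,6E)-deca-1,4,6-trien-3-ol (racemic) | C=CC(O)/C=C/C=C/CCC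
F9 | step 4 | ethyl (4E,6E,8E)-dodeca-4,6,8-trienoate | CCC/C=C/C=C/C=C/CCC(=O)OCC
F10 | step 4 | (4E,6E,8E)-dodeca-4,6,8-trien-1-ol | CCC/C=C/C=C/C=C/CCCO
F11 | step 4 | (4E,6E,8E)-dodeca-4,6,8-trien-1-yl methanesulfonate | CCC/C=C/C=C/C=C/CCCOS(C)(=O)=O
F12 | step 9 | bis(4-acetoxybenzoyl) peroxide | CC(=O)Oc1ccc(cc1)C(=O)OOC(=O)c1ccc(OC(C)=O)cc1
F13 | step 9 | (2R)-1-[(4E,6E,8E)-dodeca-4,6,8-trien-1-yloxy]-3-oxopropan-2-yl 4-acetoxybenzoate | CCC/C=C/C=C/C=C/CCCOC[C@H](C=O)OC(=O)c1ccc(OC(C)=O)cc1
F14 | step 9 | (2S)-1-[(4E,6E,8E)-dodeca-4,6,8-trien-1-yloxy]-3-hydroxypropan-2-yl 4-acetoxybenzoate | CCC/C=C/C=C/C=C/CCCOC[C@H](CO)OC(=O)c1ccc(OC(C)=O)cc1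
A1 | direct plan | (S)-glycidyl trityl ether, (2S)-2-[(trityloxy)methyl]oxirane | C1[C@@H](COC(c2ccccc2)(c2ccccc2)c2ccccc2)O1
A2 | direct plan | (4E,6E,8E)-dodeca-4,6,8-trien-1-ol | CCC/C=C/C=C/C=C/CCCO
A3 | direct plan | (2S)-1-[(4E,6E,8E)-dodeca-4,6,8-trien-1-yloxy]-3-(trityloxy)propan-2-ol | CCC/C=C/C=C/C=C/CCCOC[C@@H](COC(c1ccccc1)(c1ccccc1)c1ccccc1)O
A4 | direct plan | (2R)-1-[(4E,6E,8E)-dodeca-4,6,8-trien-1-yloxy]-3-(trityloxy)propan-2-yl 4-hydroxybenzoate | CCC/C=C/C=C/C=C/CCCOC[C@H](COC(c1ccccc1)(c1ccccc1)c1ccccc1)OC(=O)c1ccc(O)cc1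
A5 | direct plan | (1E,3E,5E)-1-iodonona-1,3,5-triene | CCC/C=C/C=C/C=C/I
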